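The route rests on cutting the C23–C24 bond of the tetracontanoyl chain, two CH2 carbons of like polarity in the unbranched polymethylene run C2–C40. Each becomes a primary radical by loss of CO2 from an even-numbered acid: heptadecyl (C24–C40) from stearic acid, and the ω-radical of C1–C23 from the mono-tyrosyl ester of tetracosanedioic acid. The key step, a nickel-electrocatalytic doubly decarboxylative cross-coupling of the two N-acyloxyphthalimides made in the same flask, delivers the target directly; its reductive radical generation spares the free phenol of the para-substituted benzene ring, which an anodic Kolbe coupling would not.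

Key step: step 2

Remark: tetracosanedioic acid (the C24 α,ω-diacid) is taken as a catalogue chemical; the target has 40 acyl carbons, no stereocentre and no C=C bond, so no stereochemical control is needed.

Step 1
Reactants: 1 tetracosanedioic acid; 2 tyrosol, 2-(4-hydroxyphenyl)ethanol
Product: 3 24-[2-(4-hydroxyphenyl)ethoxy]-24-oxotetracosanoic acid (mono-tyrosyl hydrogen tetracosanedioate)
Conditions: 1 (3 equiv), 2 (1 equiv), p-TsOH·H2O (5 mol%), toluene, reflux, Dean–Stark; cool, filter off unreacted 1 (recycled); SiO2
Reagents that add atoms: none
Why: Fischer esterification, in which only the primary aliphatic hydroxyl of 2 is acylated under acid catalysis (the phenol does not esterify at equilibrium), while the threefold excess of diacid biases the statistics toward the mono-ester and unreacted 1 should crystallise on cooling.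

Step 2
Reactants: 3 24-[2-(4-hydroxyphenyl)ethoxy]-24-oxotetracosanoic acid; 4 stearic acid (octadecanoic acid)
Product: 7 2-(4-hydroxyphenyl)ethyl tetracontanoate, via C24 redox-active ester 5 (not isolated), via stearic redox-active ester 6 (not isolated)
Conditions: (i) 3 (1 equiv), 4 (3 equiv), N-hydroxyphthalimide, DIC, THF, rt, no DMAP; (ii) NiCl2·6H2O (20 mol%), tBu3-terpyridine (20 mol%), AgNO3 (0.3 equiv), NMP/THF, Mg(+)/RVC(−), constant current, 40 °C; aq. HCl work-up, SiO2
Reagents that add atoms: N-hydroxyphthalimide, O=C1c2ccccc2C(=O)N1O (its atoms stand only in the intermediates 5 and 6 and leave again as phthalimide; none remain in 7)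
Why: DIC condenses both acids with N-hydroxyphthalimide to the redox-active esters 5 and 6, and cathodically generated low-valent terpyridine–nickel transfers one electron to each ester, which fragments into CO2, phthalimide anion and a primary alkyl radical (heptadecyl from 6, the ω-(tyrosyloxycarbonyl)docosyl radical from 5). Capture of one radical by nickel gives an alkyl–nickel species that takes up the second radical, and reductive elimination from the dialkylnickel(III) forges the C23–C24 CH2–CH2 bond; the closest known reaction type is the nickel-electrocatalytic doubly decarboxylative C(sp3)–C(sp3) coupling of two primary alkyl N-acyloxyphthalimides on a silver-nanoparticle-coated cathode, the reductive counterpart of mixed Kolbe electrolysis. No ring is closed and no stereocentre is formed. The step needs cross- over homo-coupling: both radicals are unbiased primary alkyls, so the outcome is statistical and the threefold excess of the cheap ester 6 should drive 5 into the cross-product, while the homo-dimers (an alkane without polar group and a diester with two phenols) differ from 7 in polarity and should be removable on silica. It also needs chemoselectivity toward the unprotected phenol and the alkyl ester: radical generation is reductive, so the phenol is not oxidised, DIC without DMAP activates only the carboxyl groups, and the hydrogen-bond-accepting solvent slows hydrogen-atom transfer from the O–H to the alkyl radicals.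

Compound list
1 | tetracosanedioic acid | OC(=O)CCCCCCCCCCCCCCCCCCCCCCC(=O)O | starting material
2 | tyrosol, 2-(4-hydroxyphenyl)ethanol | OCCc1ccc(O)cc1 | starting material
3 | 24-[2-(4-hydroxyphenyl)ethoxy]-24-oxotetracosanoic acid | OC(=O)CCCCCCCCCCCCCCCCCCCCCCC(=O)OCCc1ccc(O)cc1 | intermediate
4 | stearic acid (octadecanoic acid) | CCCCCCCCCCCCCCCCCC(=O)O | starting material
5 | 1,3-dioxoisoindolin-2-yl 2-(4-hydroxyphenyl)ethyl tetracosanedioate (C24 redox-active ester) | O=C(CCCCCCCCCCCCCCCCCCCCCCC(=O)OCCc1ccc(O)cc1)ON2C(=O)c3ccccc3C2=O | intermediate
6 | 1,3-dioxoisoindolin-2-yl octadecanoate (stearic redox-active ester) | CCCCCCCCCCCCCCCCCC(=O)ON1C(=O)c2ccccc2C1=O | intermediate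
7 | 2-(4-hydroxyphenyl)ethyl tetracontanoate | CCCCCCCCCCCCCCCCCCCCCCCCCCCCCCCCCCCCCCCC(=O)OCCc1ccc(O)cc1 | target

Total step count: 2
Longest linear sequence: 2 steps (1 → 3 → 7)

Steps most likely to fail (the route has only two steps, so both are ranked):

1. Step 2. The free phenol may hand a hydrogen atom or a proton to the alkyl radicals or alkyl–nickel intermediates, so that decarboxylative reduction replaces C–C bond formation. In addition, the statistical radical pairing may favour homo-coupling, and the long-chain esters may precipitate from the electrolyte. The fallback forms the same C23–C24 bond by anodic radical coupling with no phenol present and sets out from 1 and 4. Statistical acid-catalysed mono-esterification of 1 with methanol (MeOH, cat. H2SO4, toluene) should give monomethyl hydrogen tetracosanedioate F1. Mixed Kolbe electrolysis of F1 with an excess of 4 (Pt electrodes, NaOMe 5–10 mol%, MeOH/light petroleum, 50–60 °C) should give methyl tetracontanoate F2. Saponification (KOH, EtOH/toluene, reflux; then H3O+) should give tetracontanoic acid F3. Fischer esterification of F3 with tyrosol 2 (cat. p-TsOH, toluene, Dean–Stark) comes back to the route at 7.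

2. Step 1. Over-esterification to the bis-tyrosyl diester, slow conversion of the sparingly soluble diacid, and acid-promoted self-condensation of tyrosol on prolonged heating may erode the mono-ester. The fallback sets out from 1 and 2 and inverts the activation. A Mitsunobu esterification (PPh3, DIAD, THF, 0 → 40 °C, 1 in threefold excess) activates the primary alcohol of 2 instead of the acid. The carboxylic acid, far more acidic than the phenol, is the pronucleophile that reacts, so the phenol should stay free. The fallback comes back to the route at 3 without new intermediates.

Further compounds
F1 | step 2 | 24-methoxy-24-oxotetracosanoic acid (monomethyl hydrogen tetracosanedioate) | COC(=O)CCCCCCCCCCCCCCCCCCCCCCC(=O)O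
F2 | step 2 | methyl tetracontanoate | CCCCCCCCCCCCCCCCCCCCCCCCCCCCCCCCCCCCCCCC(=O)OC
F3 | step 2 | tetracontanoic acid | CCCCCCCCCCCCCCCCCCCCCCCCCCCCCCCCCCCCCCCC(=O)O
F0 | step 1 | none | none
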